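The data come from a simulation with made-up constants.

**The unit.** One percentage point of the D charged is the unit here. Each point stands as D, as G, or in an unseen rest, which is whatever the readings of D and G do not sum to. The south-west run is the asked flask itself, followed so far.

| flask | D | E | temperature | remark | time |
|---|---|---|---|---|---|
| south-west | 0.80 M | 0.96 M | −20 °C | the very flask that is asked about, followed so far |  |
| north | 1.6 M | 0.96 M | −25 °C | run made earlier |  |
| flask | 0.80 M | 0.960 M | −20 °C |  | 4.0 h |

| run | time / min | G / % | D / % |
|---|---|---|---|
| south-west | 12.0 | 16.2 | 71.1 |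
| south-west | 40.0 | 31.2 | 13.2 |
| south-west | 60.0 | 32.9 | 7.0 |
| south-west | 90.0 | 33.1 | 2.4 |
| south-west | 150 | 35.4 | 0 |
| north | 1.00 | 0.4 | 100.1 |
| north | 2.00 | 1.0 | 98.9 |
| north | 3.00 | 0.9 | 98.3 |
| north | 4.00 | 2.9 | 97.5 |
| north | 5.00 | 4.7 | 94.7 |

(each reading ± 0.5 percentage points)

- winter: change nothing and wait 80 min more
- noon: at 4.0 h take out 90 % of the G then present, then wait 80 min
- dusk: at 4.0 h raise the temperature by 25 K, then wait 80 min
- summer: at 4.0 h add E, 50.0 % of the amount charged, then wait 80 min

- removed G is counted in
- additions bring no volume worth counting

- G, in percent of the D first charged, at 4.0 h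
- which option adds most G ("none" when 2 percentage points or less is all one gets) (winter / noon / dusk / summer / none)
- G present, with what was taken out counted in, in percent of the D first charged, after winter
- G present, with what was taken out counted in, in percent of the D first charged, after noon

**First link.** D reads 0 % at 150 min, so in this flask winter and summer promise no gain over 2 percentage points.

**Second link.** Rest over G reads 0.784 at 12.0 min, 1.78 at 40.0 min and 1.82 at 150 min. It climbs, then stands, with G still present. I read that as a balance between G and the rest, not a dead end.

**Third link.** Follow one molecule past the fork: its chance of being found as G is 35.4 %, my figure for now.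

**Fourth link.** Noon removes 90 % of the G, and I expect the points remaining in the flask to split afresh. The ratio read steady by 40.0 min, and the wait is longer, so I count 56.0 %. Dusk stays open: the runs stand at −20 °C and −25 °C, and dusk warms this flask by 25 K.

**Weak link.** That ratio rests on one pair of readings. Pooling the four from 40.0 min onward gives the split ratio 1.85, rest over G at balance. So I reckon G at 35.1 % now, and the count after noon at 55.6 %.

**The forecast.** It gives 35.5 % now, 36 % after winter, 36 % after noon, and none as best, on the suggestion that “G is formed from D and then consumed by remaining D”.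

**The flask.** The rest proves to be J.

    D + E + G → 2 G (k = 0.641 M⁻² min⁻¹, Ea = 38.0 kJ mol⁻¹)
    D + E → G (k = 0.00296 M⁻¹ min⁻¹, Ea = 65.0 kJ mol⁻¹)
    G ⇌ J (K = 1.90, k = 0.227 min⁻¹, Ea = 78.0 kJ mol⁻¹, ΔH = −37.0 kJ mol⁻¹)
    (constants at −20 °C)

The flask gives 34.5 % now, 34.5 % after winter and 54.8 % after noon, against the 55.6 % reckoned. Dusk is best, adding 37 points to noon's 20 points. A neighbouring flask charged with 0.58 M of E has 0.725 equiv to D at the same temperature. With E as limiting reagent, I reckon that 72.5 % of the D reacts, and the split ratio puts 25.4 % of the charge in G. That neighbouring flask gives 25.0 % G, with 28 % of its D and 0.066 % of its E remaining.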